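**Retrosynthetic overview**

- The target is reached from (2R)-5,8-dimethoxy-2-pentadecylchroman-4-one by cleavage of both aryl methyl ethers; that ketone comes from a cis-4-silyloxychroman-5-ol by O-methylation, desilylation and oxidation at C4.
- The strategy rests on ring A (C4a, C5, C6, C7, C8, C8a), a benzene ring with oxygen at C5 and C8 (para) and hydrogen at C6 and C7. It is cut at C7–C8, C5–C6 and C4a–C5 into a chromium methoxycarbene on C6 of a dihydropyran (C8 with its oxygen, C8a, C4a), one CO ligand (C5 with its hydroxyl) and ethyne (C6, C7).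
- The carbene complex comes from C6 lithiation of a (2R,4S)-4-silyloxy-2-pentadecyl-3,4-dihydro-2H-pyran, Cr(CO)6 and methyl triflate; the silyl ether comes from 1,2-reduction and silylation of (2R)-2-pentadecyl-2,3-dihydro-4H-pyran-4-one.
- The pyranone comes from a catalytic asymmetric hetero-Diels–Alder reaction of hexadecanal with Danishefsky's diene, which sets C2, the only stereocentre of the target.
- Ring order: ring B (the oxygen ring) first, ring A last.

Key step: step 5

Assumption: the sense of induction in step 1 is assigned by analogy with BINOL–titanium-catalysed additions to unbranched aliphatic aldehydes, where the (S)-ligand is expected to lead to the (2R)-pyranone; should the opposite sense be found, (R)-BINOL would be used with no other change.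

Remark on protecting groups: the C4 alcohol is carried as a triisopropylsilyl ether, not a tert-butyldimethylsilyl ether, because the Si–CH3 groups of the latter can be deprotonated by tert-butyllithium in step 4. The C5 phenol is capped as a methyl ether, which cannot migrate to the C4 oxygen and falls together with the C8 methyl ether in the last step.

**Step 1**
Reactants: 1 hexadecanal; 2 (E)-1-methoxy-3-(trimethylsilyloxy)buta-1,3-diene
Product: 4 (2R)-2-pentadecyl-2,3-dihydro-4H-pyran-4-one, via silyl aldol adduct 3 (not isolated)
Conditions: (S)-BINOL (20 mol %), Ti(OiPr)4 (20 mol %), 4 Å MS, Et2O, −20 °C; then CF3CO2H, CH2Cl2, 0 °C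
Reagents that add atoms: none
Why: A BINOL–titanium-catalysed Mukaiyama aldol addition of the siloxydiene to the aldehyde, followed by acid-promoted cyclisation with loss of methanol (a formal hetero-Diels–Alder reaction), is established for unbranched aliphatic aldehydes, and the chiral titanium complex shields one face of the aldehyde so that C2 should be set as R.

**Step 2**
Reactants: 4 (2R)-2-pentadecyl-2,3-dihydro-4H-pyran-4-one
Product: 5 (2R,4S)-2-pentadecyl-3,4-dihydro-2H-pyran-4-ol
Conditions: NaBH4, CeCl3·7H2O, MeOH, −78 °C; work-up without acid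
Reagents that add atoms: none
Why: Luche 1,2-reduction of the vinylogous ester carbonyl should deliver hydride axially to the half-chair that holds the C2 chain equatorial, giving the cis (4S) allylic alcohol; this centre is oxidised again in step 8, so its ratio is not critical.

**Step 3**
Reactants: 5 (2R,4S)-2-pentadecyl-3,4-dihydro-2H-pyran-4-ol
Product: 6 (2R,4S)-2-pentadecyl-4-(triisopropylsilyloxy)-3,4-dihydro-2H-pyran
Conditions: TIPSCl, imidazole, DMAP (cat.), DMF, rt
Reagents that add atoms: triisopropylsilyl chloride (TIPSCl), CC(C)[Si](Cl)(C(C)C)C(C)C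
Why: Base-mediated silylation of a secondary allylic alcohol avoids the acid that would trigger allylic (Ferrier-type) ionisation of the enol ether, and the triisopropylsilyl group has no acidic Si–CH3 protons for the next step.

**Step 4**
Reactants: 6 (2R,4S)-2-pentadecyl-4-(triisopropylsilyloxy)-3,4-dihydro-2H-pyran; 7 chromium hexacarbonyl, Cr(CO)6
Product: 10 pentacarbonyl{methoxy[(2R,4S)-2-pentadecyl-4-(triisopropylsilyloxy)-3,4-dihydro-2H-pyran-6-yl]methylidene}chromium, via lithio dihydropyran 8 (not isolated), via lithium acylchromate 9 (not isolated)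
Conditions: t-BuLi (2 equiv), THF, −78 → 0 °C, 1 h; Cr(CO)6, −78 °C → rt; solvent exchange; MeOTf, CH2Cl2, 0 °C → rt
Reagents that add atoms: methyl trifluoromethanesulfonate (MeOTf), COS(=O)(=O)C(F)(F)F
Why: Oxygen-directed vinylic deprotonation at C6 of the cyclic enol ether (as practised on silyl-protected glycals) gives 8, surplus tert-butyllithium is consumed by THF at 0 °C, addition of 8 to a CO ligand gives acylchromate 9, and O-methylation by the hard electrophile completes a Fischer carbene synthesis that leaves the silyl ether and both stereocentres untouched.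

**Step 5**
Reactants: 10 pentacarbonyl{methoxy[(2R,4S)-2-pentadecyl-4-(triisopropylsilyloxy)-3,4-dihydro-2H-pyran-6-yl]methylidene}chromium; 11 ethyne
Product: 13 (2R,4S)-8-methoxy-2-pentadecyl-4-(triisopropylsilyloxy)chroman-5-ol, via Cr(CO)3 arene complex 12 (not isolated)
Conditions: HC≡CH (1 atm), THF (0.02 M), 50 °C; then air, MeCN, rt
Reagents that add atoms: none
Why: Thermal loss of one CO ligand from 10 lets ethyne coordinate and insert into the chromium–carbene bond, CO insertion then gives a chromium-bound dienylketene, and this closes ring A by 6π electrocyclisation between the ketene carbon and the ring B alkene carbon next to C4 (the C4a–C5 bond), before tautomerisation to the phenol held as arene complex 12, which air strips of its Cr(CO)3 unit. This is the Dötz benzannulation, and its closest precedent is the reaction of 3,4-dihydro-2H-pyran-6-yl and glycal-derived chromium methoxycarbenes with alkynes to give chroman-5-ols. Because the enol ether double bond of ring B is the alkenyl arm of the carbene, O1 ends on C8a, the carbene carbon becomes C8 with its methoxy group, the inserted CO becomes C5 with its hydroxyl para to it, and the two ethyne carbons become C6 and C7, which also makes C7–C8 and C5–C6. No stereocentre is created, and C2 and C4 are sp3 centres outside the reacting π system, so they are not touched. The selectivity needed is phenol formation over cyclobutenone, indene and furan products and over uptake of a second ethyne; the alkenyl methoxycarbene, the ether solvent, the moderate temperature and a dilute solution under one atmosphere of the symmetrical alkyne (no regiochemical issue) should secure it.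

**Step 6**
Reactants: 13 (2R,4S)-8-methoxy-2-pentadecyl-4-(triisopropylsilyloxy)chroman-5-ol
Product: 14 (2R,4S)-5,8-dimethoxy-2-pentadecyl-4-(triisopropylsilyloxy)chroman
Conditions: MeI, K2CO3, DMF (degassed), rt, argon
Reagents that add atoms: iodomethane (MeI), CI
Why: Williamson O-methylation of the phenoxide removes the oxidation-prone 4-methoxyphenol and the ortho-hydroxybenzyl ether (a quinone methide precursor) before C4 is deprotected and oxidised.

**Step 7**
Reactants: 14 (2R,4S)-5,8-dimethoxy-2-pentadecyl-4-(triisopropylsilyloxy)chroman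
Product: 15 (2R,4S)-5,8-dimethoxy-2-pentadecylchroman-4-ol
Conditions: Bu4NF, THF, rt → 40 °C
Reagents that add atoms: none
Why: Fluoride-induced cleavage of the silyl ether is non-acidic, so the electron-rich benzylic C4–O bond does not ionise, and the aryl methyl ethers are inert to it.

**Step 8**
Reactants: 15 (2R,4S)-5,8-dimethoxy-2-pentadecylchroman-4-ol
Product: 16 (2R)-5,8-dimethoxy-2-pentadecylchroman-4-one
Conditions: Pr4N[RuO4] (5 mol %), N-methylmorpholine N-oxide, 4 Å MS, CH2Cl2, rt
Reagents that add atoms: none
Why: Ley–Griffith oxidation converts the secondary benzylic alcohol to the ketone under neutral conditions that should neither dehydrate the chromanol nor open ring B, so C2 keeps its configuration.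

**Step 9**
Reactants: 16 (2R)-5,8-dimethoxy-2-pentadecylchroman-4-one
Product: 17 (2R)-5,8-dihydroxy-2-pentadecylchroman-4-one
Conditions: BBr3 (5 equiv), CH2Cl2, −78 → 0 °C; then H2O (degassed)
Reagents that add atoms: none
Why: Lewis acid cleavage of aryl methyl ethers by BBr3 should remove the C5 methyl with chelation assistance from the C4 carbonyl and the C8 methyl as an ordinary anisole, while O1 is deactivated by conjugation with the ketone and the low temperature limits retro-oxa-Michael opening of ring B.

**Compound list**

1 | hexadecanal | CCCCCCCCCCCCCCCC=O | starting material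
2 | (E)-1-methoxy-3-(trimethylsilyloxy)buta-1,3-diene | CO/C=C/C(=C)O[Si](C)(C)C | starting material
3 | (5R,1E)-1-methoxy-5-(trimethylsilyloxy)icos-1-en-3-one | CCCCCCCCCCCCCCC[C@@H](O[Si](C)(C)C)CC(=O)/C=C/OC | intermediate (not isolated)
4 | (2R)-2-pentadecyl-2,3-dihydro-4H-pyran-4-one | CCCCCCCCCCCCCCC[C@@H]1CC(=O)C=CO1 | intermediate
5 | (2R,4S)-2-pentadecyl-3,4-dihydro-2H-pyran-4-ol (cis) | CCCCCCCCCCCCCCC[C@@H]1C[C@H](O)C=CO1 | intermediate
6 | (2R,4S)-2-pentadecyl-4-(triisopropylsilyloxy)-3,4-dihydro-2H-pyran (cis) | CCCCCCCCCCCCCCC[C@@H]1C[C@H](O[Si](C(C)C)(C(C)C)C(C)C)C=CO1 | intermediate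
7 | chromium hexacarbonyl, Cr(CO)6 | O=C=[Cr](=C=O)(=C=O)(=C=O)(=C=O)=C=O | starting material
8 | [(2R,4S)-2-pentadecyl-4-(triisopropylsilyloxy)-3,4-dihydro-2H-pyran-6-yl]lithium | CCCCCCCCCCCCCCC[C@@H]1C[C@H](O[Si](C(C)C)(C(C)C)C(C)C)C=C([Li])O1 | intermediate (not isolated)
9 | lithium pentacarbonyl{[(2R,4S)-2-pentadecyl-4-(triisopropylsilyloxy)-3,4-dihydro-2H-pyran-6-yl]carbonyl}chromate | CCCCCCCCCCCCCCC[C@@H]1C[C@H](O[Si](C(C)C)(C(C)C)C(C)C)C=C(O1)C([O-])=[Cr](=C=O)(=C=O)(=C=O)(=C=O)=C=O.[Li+] | intermediate (not isolated)
10 | pentacarbonyl{methoxy[(2R,4S)-2-pentadecyl-4-(triisopropylsilyloxy)-3,4-dihydro-2H-pyran-6-yl]methylidene}chromium | CCCCCCCCCCCCCCC[C@@H]1C[C@H](O[Si](C(C)C)(C(C)C)C(C)C)C=C(O1)C(OC)=[Cr](=C=O)(=C=O)(=C=O)(=C=O)=C=O | intermediate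
11 | ethyne | C#C | starting material
12 | tricarbonyl{η6-[(2R,4S)-8-methoxy-2-pentadecyl-4-(triisopropylsilyloxy)chroman-5-ol]}chromium, Cr(CO)3 bound to ring A (written as two components because the hapticity cannot be expressed) | CCCCCCCCCCCCCCC[C@@H]1C[C@H](O[Si](C(C)C)(C(C)C)C(C)C)c2c(O)ccc(OC)c2O1.O=C=[Cr](=C=O)=C=O | intermediate (not isolated)
13 | (2R,4S)-8-methoxy-2-pentadecyl-4-(triisopropylsilyloxy)chroman-5-ol (cis) | CCCCCCCCCCCCCCC[C@@H]1C[C@H](O[Si](C(C)C)(C(C)C)C(C)C)c2c(O)ccc(OC)c2O1 | intermediate
14 | (2R,4S)-5,8-dimethoxy-2-pentadecyl-4-(triisopropylsilyloxy)chroman | CCCCCCCCCCCCCCC[C@@H]1C[C@H](O[Si](C(C)C)(C(C)C)C(C)C)c2c(OC)ccc(OC)c2O1 | intermediate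
15 | (2R,4S)-5,8-dimethoxy-2-pentadecylchroman-4-ol | CCCCCCCCCCCCCCC[C@@H]1C[C@H](O)c2c(OC)ccc(OC)c2O1 | intermediate
16 | (2R)-5,8-dimethoxy-2-pentadecylchroman-4-one | CCCCCCCCCCCCCCC[C@@H]1CC(=O)c2c(OC)ccc(OC)c2O1 | intermediate
17 | (2R)-5,8-dihydroxy-2-pentadecylchroman-4-one | CCCCCCCCCCCCCCC[C@@H]1CC(=O)c2c(O)ccc(O)c2O1 | target

**Step count**

Total: 9 steps. Longest linear sequence: 9 steps, from hexadecanal.

**Steps most likely to fail**

1. Step 5. Ethyne may oligomerise on the carbene complex or be taken up twice, its low concentration in solution may let the complex decompose before insertion, and the 4-methoxyphenol may be over-oxidised during decomplexation. The fallback sets out from 10 and replaces the gas by a liquid ethyne equivalent with a removable group. Heating 10 with trimethylsilylethyne in THF at 50 °C should give the tricarbonylchromium arene complex F1, which on exposure to air should release (2R,4S)-8-methoxy-2-pentadecyl-4-(triisopropylsilyloxy)-6-(trimethylsilyl)chroman-5-ol F2, with silicon next to the hydroxyl as expected for a terminal alkyne. Brief ipso-protodesilylation of this strongly activated arylsilane with CF3CO2H in CH2Cl2 at 0 °C comes back to the route at 13.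

2. Step 4. Surplus tert-butyllithium may attack Cr(CO)6, the vinylic deprotonation may stay incomplete, and the O-alkylation of the acylchromate may be inefficient. The fallback sets out from 6 and separates metalation from carbene formation. Lithiation of 6 as before and quenching with Bu3SnCl should give tributyl[(2R,4S)-2-pentadecyl-4-(triisopropylsilyloxy)-3,4-dihydro-2H-pyran-6-yl]stannane F3, which can be purified. Tin–lithium exchange with exactly one equivalent of n-BuLi in THF at −78 °C then gives 8 free of other bases, and Cr(CO)6 followed by MeOTf comes back to the route at 10.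

3. Step 9. The Lewis acid may open ring B by retro-oxa-Michael reaction, with loss of configuration at C2 on reclosure, or may leave the C8 methyl ether partly uncleaved. The fallback sets out from 16 and avoids a Lewis acid. Oxidative demethylation with (NH4)2Ce(NO3)6 in MeCN–H2O at 0 °C should give (2R)-2-pentadecyl-2,3-dihydro-4H-chromene-4,5,8-trione F4, and immediate reduction of this quinone with Na2S2O4 in EtOAc–H2O comes back to the route at 17.

**Further compounds**

F1 | step 5 | tricarbonyl{η6-[(2R,4S)-8-methoxy-2-pentadecyl-4-(triisopropylsilyloxy)-6-(trimethylsilyl)chroman-5-ol]}chromium (written as two components) | CCCCCCCCCCCCCCC[C@@H]1C[C@H](O[Si](C(C)C)(C(C)C)C(C)C)c2c(O)c([Si](C)(C)C)cc(OC)c2O1.O=C=[Cr](=C=O)=C=O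
F2 | step 5 | (2R,4S)-8-methoxy-2-pentadecyl-4-(triisopropylsilyloxy)-6-(trimethylsilyl)chroman-5-ol | CCCCCCCCCCCCCCC[C@@H]1C[C@H](O[Si](C(C)C)(C(C)C)C(C)C)c2c(O)c([Si](C)(C)C)cc(OC)c2O1
F3 | step 4 | tributyl[(2R,4S)-2-pentadecyl-4-(triisopropylsilyloxy)-3,4-dihydro-2H-pyran-6-yl]stannane | CCCCCCCCCCCCCCC[C@@H]1C[C@H](O[Si](C(C)C)(C(C)C)C(C)C)C=C(O1)[Sn](CCCC)(CCCC)CCCC
F4 | step 9 | (2R)-2-pentadecyl-2,3-dihydro-4H-chromene-4,5,8-trione | CCCCCCCCCCCCCCC[C@@H]1CC(=O)C2=C(O1)C(=O)C=CC2=O
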